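(All runs were generated by integration with constants of no real substance; scatter was added.)

Per minute is the unit to count in. If G goes to E with a first-order constant k, then N = k·t is a plain number of turnovers, and N times the share of G standing gives the E made, before any loss of E.

| flask | G | temperature | remark | time |
|---|---|---|---|---|
| east | 0.013 M | 10 °C | run made earlier |  |
| west | 0.030 M | 25 °C | run made earlier |  |
| Thursday's | 0.020 M |  | at 15 °C until 1.0 h, from then on at 35 °C | 2.0 h |
| Tuesday's | 0.020 M | 15 °C |  | 2.0 h |
| Monday's | 0.020 M | 35 °C |  | 2.0 h |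

| run | time / min | E / % | G / % |
|---|---|---|---|
| east | 30.0 | 0.4 | 91.5 |
| east | 60.0 | 1.0 | 84.8 |
| east | 90.0 | 2.4 | 79.4 |
| east | 120 | 1.6 | 74.3 |
| west | 10.0 | 1.1 | 75.8 |
| west | 25.0 | 3.5 | 57.6 |
| west | 50.0 | 6.2 | 44.5 |
| west | 80.0 | 8.6 | 39.1 |

(standard deviation of a reading: 0.5 percentage points)

- the numbers in the tables scatter by 0.5 percentage points (one standard deviation)
- a reading or a percentage of E counts all its forms, free or not

- which flask leads in amount of E, in percent of the G charged ("all alike" within 1.5 percentage points) (Thursday's / Tuesday's / Monday's / all alike)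
- how much E is there at the end, in percent of the G charged: Thursday's
- how much E is there at the end, in percent of the G charged: Tuesday's
- how much E is there at the end, in percent of the G charged: Monday's

What is k? West's last E, 8.6%, divided by the time integral of [G] as a share of the charge, reads 0.00195 min⁻¹. East's last two readings, taken together against their scatter, read 2.19 × 10⁻⁴ min⁻¹. Taking ln k as straight in temperature, we get a factor 4.30 from west's temperature to either flask temperature, so we reckon k as 0.00838 min⁻¹ when hot, at 35 °C, and 4.54 × 10⁻⁴ min⁻¹ when cold, at 15 °C.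

How many turnovers does each flask get? Tuesday's gets 0.0545, the turnover count, and Monday's gets 1.01, far more. Thursday's, cold until 1.0 h and hot after, gets 0.530.

How much G stands under them? We take east's last 74.3% for cold hours and west's last 39.1% for hot ones; west's G readings flatten in what looks like a pre-equilibrium. Our count of E made is then 4.05% for Tuesday's, 21.7% for Thursday's and 39.3% for Monday's, which leads.

The forecast calls E's making “a slow, nearly irreversible leak from G” and names Monday's as leader, with 20% for Thursday's, 3.3% for Tuesday's and 32% for Monday's, lower than our count of E made.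

The flasks give 17.7% for Thursday's, 4.06% for Tuesday's and 20.7% for Monday's, so Monday's leads, with less E than the forecast said.

    G → E (k = 0.00911 min⁻¹, Ea = 106 kJ mol⁻¹)
    2 G ⇌ Q (K = 51.3 L mol⁻¹, k = 1.37 L mol⁻¹ min⁻¹, Ea = 72.0 kJ mol⁻¹, ΔH = −9.00 kJ mol⁻¹)
    E → D (k = 0.0130 min⁻¹, Ea = 84.0 kJ mol⁻¹)
    Z ⇌ E, rate k4*(cs4 - [E]) while solid is left; crystals form when [E] > cs4 (solubility = 15.0 mM, k = 0.140 min⁻¹)
    E → L (k = 2.11 × 10⁻⁵ min⁻¹, Ea = 122 kJ mol⁻¹)
    (constants at 35 °C)

At 2.00 h Monday's also holds 24.9% D, which makes 45.6% of E and D together, against our 39.3% made in 1.01 turnovers.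

Thursday's read at 30 min, still cold, has 0.0136 turnovers, which on east's first 91.5% of G gives 1.25% E. The flask gives 1.36%.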